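**Plan** (carotenoid numbering: C1 = gem-dimethyl carbon, C3 = oxygenated carbon, C5 = methyl-bearing alkene carbon, C6 = chain-bearing carbon)

- Retrosynthesis: the polyene is cut at C11=C12 and C11′=C12′ (two Wittig unions, C15 + C10 + C15), each C15 unit at C10–C9 and C7=C8 (Grignard/phosphonium salt, cross-metathesis), and the end-group ring at its C6–C1 bond.
- Enabling feature: in the 3-oxo ring, C6 is the γ-carbon of the enone C3(=O)–C4=C5 and its neighbour C1 is a quaternary gem-dimethyl carbon tied back to the carbonyl through C2. The C6–C1 bond is thus the union of a dienolate terminus with a tertiary cation, so the ring can come from a cyclobutanone (C3, C4, C1, C2) carrying C5=C6 as an alkenyl arm on C4, by C4–C1 heterolysis and C6–C1 reclosure (four- to six-membered).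
- Forward: cyclopropyl sulfide + enynal → cyclobutanone → enantioselective ring expansion to the (S)-4-alkynyl enone → (3R,6S)-alcohol → vinyl group → C13 enone → one C15 phosphonium salt for both end groups (one portion silylated) → two successive Wittig reactions with the C10 dialdehyde → oxidation of the free-hydroxyl end → desilylation.
- Stereochemistry: C6 and C6′ come from the catalyst in the ring expansion (one intermediate feeds both rings); C3′ from a catalyst-controlled ketone reduction; the E alkenes from Wittig/metathesis selectivity and thermal equilibration.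
- The enone of the oxo ring is unveiled only in the penultimate step, because its C6–H is base-labile; the other ring is carried as a silyl ether from the first Wittig reaction onward.

Key step: step 4

Remark on the chemistry: the sense of induction of the oxazaborolidine catalyst of step 5 is assigned from the accepted model for the (S)-catalyst; if experiment showed the opposite sense, the enantiomeric catalyst would be used without other change.

**Step 1**
Reactants: 1 3-(trimethylsilyl)prop-2-ynal; 2 2-(triphenyl-λ5-phosphanylidene)propanal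
Product: 3 (2E)-2-methyl-5-(trimethylsilyl)pent-2-en-4-ynal
Conditions: CH2Cl2, 0 °C to rt
Reagents that add atoms: none
Why: Wittig olefination with the formyl-stabilised ylide is E-selective, and the ynal is much more electrophilic than the enal formed, so a single olefination to the (E)-enynal is expected.

**Step 2**
Reactants: 4 2-methylpropene; 5 chloromethyl phenyl sulfide
Product: 7 rac-[(2,2-dimethylcyclopropyl)sulfanyl]benzene, via potassium chloro(phenylsulfanyl)methanide 6 (not isolated)
Conditions: KOtBu, excess condensed 4, pentane, −15 °C to rt, sealed vessel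
Reagents that add atoms: none
Why: Base-induced α-elimination of the chloromethyl sulfide gives (phenylthio)carbene, which adds to the electron-rich 1,1-disubstituted alkene in a [2+1] cyclopropanation; the one stereocentre is formed racemic and is erased in step 4.

**Step 3**
Reactants: 7 rac-[(2,2-dimethylcyclopropyl)sulfanyl]benzene; 3 (2E)-2-methyl-5-(trimethylsilyl)pent-2-en-4-ynal
Product: 10 rac-3,3-dimethyl-2-[(2E)-5-(trimethylsilyl)pent-2-en-4-yn-2-yl]cyclobutan-1-one, via the lithiated cyclopropyl sulfide 8 (not isolated), via the cyclopropyl carbinol 9 (not isolated)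
Conditions: n-BuLi, THF, 0 °C; 3, −78 °C; then 48% aq HBF4, Et2O, 0 °C to rt
Reagents that add atoms: water, O
Why: Lithiation of the cyclopropyl C–H next to sulfur, 1,2-addition to the enal and acid-induced cyclopropylcarbinyl-to-cyclobutyl ring expansion (a sulfur-assisted semipinacol-type rearrangement, the thionium ion being hydrolysed to the ketone) is an established cyclobutanone synthesis; the more substituted ring carbon (CMe2) migrates and so becomes C3, the E alkene is the thermodynamic isomer of the allyl cation, and the new α-stereocentre is racemic by design.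

**Step 4**
Reactants: 10 rac-3,3-dimethyl-2-[(2E)-5-(trimethylsilyl)pent-2-en-4-yn-2-yl]cyclobutan-1-one
Product: 11 (4S)-3,5,5-trimethyl-4-[(trimethylsilyl)ethynyl]cyclohex-2-en-1-one
Conditions: 20 mol % 3,3-diphenyl-1-(2-methylphenyl)tetrahydro-1H,3H-pyrrolo[1,2-c][1,3,2]oxazaborole protonated with HN(SO2CF3)2 (cationic o-tolyl oxazaborolidine of the enantiomeric series that gives the (4S)-enone), CH2Cl2 (0.02 M), −40 to −20 °C
Reagents that add atoms: none
Why: Proposed new method: (cyclobutanone numbering) the chiral boron Lewis acid binds the ketone oxygen of rac-10 and triggers heterolysis of the strained C2–C3 bond, which is allylic to the side-chain alkene and ends at a carbon able to carry a tertiary cation, so that an achiral zwitterion results (boron dienolate O–C1=C2–C(Me)=CH–C≡C tethered through C4 to a 2-propyl-type cation) and both enantiomers of 10 converge on it. The cation is then captured by the γ-carbon of the dienolate (the CH next to the alkyne), which closes the six-membered ring by a 6-enolendo attack on the trigonal cationic carbon, a formal suprafacial 1,3-shift of C3 that inserts the two alkene carbons into the four-membered ring and releases the conjugated enone. The closest known reaction types are the acid-promoted rearrangement of 2-vinylcyclobutanones to cyclohexenones and the Lewis-acid opening of 3-donor-substituted cyclobutanones to 1,4-zwitterions; only the enantioselective version is new, and it rests on the established ability of cationic oxazaborolidines to shield one face of a bound carbonyl partner. The single new stereocentre (C4 of 11) is set in the C–C bond formation: the cation hangs on the C4 tether next to the boron-bound oxygen, is forced to the open face of the dienolate by the aryl groups of the catalyst and adds to the γ-carbon from that face, while the E alkene keeps H inside and the alkyne outside. The step needs γ- over α-recombination (α merely regenerates 10, so it is harmless), C2–C3 over acyl C1–C2 cleavage (secured by the gem-dimethyl group that stabilises the cation) and no proton-initiated 1,2-acyl shift or proton loss from the cation (aprotic medium, low temperature, an alkene made electron-poor by the alkyne, and a slim alkynyl group that lets the congested quaternary–tertiary bond form).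

**Step 5**
Reactants: 11 (4S)-3,5,5-trimethyl-4-[(trimethylsilyl)ethynyl]cyclohex-2-en-1-one
Product: 13 (1R,4R)-4-ethynyl-3,5,5-trimethylcyclohex-2-en-1-ol, via the silylalkynyl alcohol 12 (not isolated)
Conditions: (S)-1-methyl-3,3-diphenyltetrahydro-1H,3H-pyrrolo[1,2-c][1,3,2]oxazaborole (20 mol %), catecholborane, toluene, −78 °C; then K2CO3, MeOH, rt
Reagents that add atoms: none
Why: Corey–Bakshi–Shibata reduction delivers hydride to the carbonyl under catalyst control (alkenyl arm as the large group) and without base, which should set the (1R) carbinol cis to the alkynyl group and leave the labile C4–H untouched, after which methanolic carbonate cleaves the C(sp)–Si bond now that no enone is present (the C4 descriptor changes from S to R only because the priorities change).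

**Step 6**
Reactants: 13 (1R,4R)-4-ethynyl-3,5,5-trimethylcyclohex-2-en-1-ol
Product: 14 (1R,4S)-4-ethenyl-3,5,5-trimethylcyclohex-2-en-1-ol
Conditions: H2 (1 atm), Pd on CaCO3 poisoned with Pb(OAc)2 (Lindlar catalyst), quinoline, EtOAc, rt
Reagents that add atoms: none
Why: Lindlar semi-hydrogenation reduces the terminal alkyne to the vinyl group and leaves the trisubstituted ring alkene alone; no stereocentre is touched.

**Step 7**
Reactants: 14 (1R,4S)-4-ethenyl-3,5,5-trimethylcyclohex-2-en-1-ol
Product: 15 (3E)-4-[(1S,4R)-4-hydroxy-2,6,6-trimethylcyclohex-2-en-1-yl]but-3-en-2-one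
Conditions: methyl vinyl ketone (5 equiv), second-generation Hoveyda–Grubbs catalyst, [1,3-bis(2,4,6-trimethylphenyl)imidazolidin-2-ylidene]dichloro(2-isopropoxybenzylidene)ruthenium (5 mol %), CH2Cl2, 40 °C
Reagents that add atoms: methyl vinyl ketone, CC(=O)C=C
Why: Olefin cross-metathesis of the monosubstituted alkene with an electron-poor partner gives the E enone selectively (thermodynamic control), the trisubstituted ring alkene being inert to the ruthenium carbene.

**Step 8**
Reactants: 15 (3E)-4-[(1S,4R)-4-hydroxy-2,6,6-trimethylcyclohex-2-en-1-yl]but-3-en-2-one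
Product: 16 (1E)-1-[(1S,4R)-4-hydroxy-2,6,6-trimethylcyclohex-2-en-1-yl]-3-methylpenta-1,4-dien-3-ol (both epimers at the new carbinol carbon)
Conditions: vinylmagnesium bromide (3 equiv), THF, −78 to 0 °C; aq NH4Cl
Reagents that add atoms: vinylmagnesium bromide, C=C[Mg]Br
Why: Grignard 1,2-addition to the enone carbonyl (the hindered β-carbon disfavours conjugate addition) after deprotonation of the ring hydroxyl gives the bis-allylic tertiary alcohol, whose new carbinol centre is unselective but is destroyed in step 9.

**Step 9**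
Reactants: 16 (1E)-1-[(1S,4R)-4-hydroxy-2,6,6-trimethylcyclohex-2-en-1-yl]-3-methylpenta-1,4-dien-3-ol
Product: 17 [(2E,4E)-5-[(1S,4R)-4-hydroxy-2,6,6-trimethylcyclohex-2-en-1-yl]-3-methylpenta-2,4-dien-1-yl]triphenylphosphonium bromide
Conditions: PPh3·HBr, MeOH, rt; crystallisation
Reagents that add atoms: triphenylphosphine hydrobromide, [Br-].[PH+](c1ccccc1)(c1ccccc1)c1ccccc1
Why: Acid ionises the doubly allylic tertiary alcohol far faster than the secondary ring alcohol and triphenylphosphine captures the pentadienyl cation at its unhindered primary terminus (SN1 with allylic transposition, the standard C15 Wittig-salt synthesis), giving the conjugated dienyl salt with the thermodynamically preferred E geometry, purified by crystallisation.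

**Step 10**
Reactants: 17 [(2E,4E)-5-[(1S,4R)-4-hydroxy-2,6,6-trimethylcyclohex-2-en-1-yl]-3-methylpenta-2,4-dien-1-yl]triphenylphosphonium bromide (about half of the material; the rest is kept for step 12)
Product: 18 [(2E,4E)-5-[(1S,4R)-4-{[tert-butyl(dimethyl)silyl]oxy}-2,6,6-trimethylcyclohex-2-en-1-yl]-3-methylpenta-2,4-dien-1-yl]triphenylphosphonium bromide
Conditions: N-(tert-butyldimethylsilyl)-N-methyltrifluoroacetamide (1.5 equiv), MeCN, 40 °C; volatiles removed in vacuo, precipitation from EtOAc/Et2O
Reagents that add atoms: N-(tert-butyldimethylsilyl)-N-methyltrifluoroacetamide, CN(C(=O)C(F)(F)F)[Si](C)(C)C(C)(C)C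
Why: Silyl transfer from the N-silyl amide to the secondary allylic hydroxyl (O-silylation) runs under neutral, halide-free conditions, so the bromide counter-ion, the acidic P–CH2 group and the allylic system should stay unchanged; this masks the ring that is to keep its hydroxyl, so that only the other ring is oxidised later.

**Step 11**
Reactants: 18 [(2E,4E)-5-[(1S,4R)-4-{[tert-butyl(dimethyl)silyl]oxy}-2,6,6-trimethylcyclohex-2-en-1-yl]-3-methylpenta-2,4-dien-1-yl]triphenylphosphonium bromide; 19 (2E,4E,6E)-2,7-dimethylocta-2,4,6-trienedial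
Product: 21 (2E,4E,6E,8E,10E,12E)-13-[(1S,4R)-4-{[tert-butyl(dimethyl)silyl]oxy}-2,6,6-trimethylcyclohex-2-en-1-yl]-2,7,11-trimethyltrideca-2,4,6,8,10,12-hexaenal, via the silyloxy phosphonium ylide 20 (not isolated)
Conditions: 19 (3 equiv), NaOMe, MeOH/CH2Cl2, 0 °C to rt; then heptane, 80 °C, dark
Reagents that add atoms: none
Why: Wittig olefination of the semi-stabilised allylic ylide with an excess of the symmetrical dialdehyde should stop at mono-olefination, the silyl ether being stable to methoxide at room temperature, and the Z/E mixture at the new double bond is equilibrated thermally to the all-E polyene as usual for carotenoid apo-aldehydes.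

**Step 12**
Reactants: 21 (2E,4E,6E,8E,10E,12E)-13-[(1S,4R)-4-{[tert-butyl(dimethyl)silyl]oxy}-2,6,6-trimethylcyclohex-2-en-1-yl]-2,7,11-trimethyltrideca-2,4,6,8,10,12-hexaenal; 17 [(2E,4E)-5-[(1S,4R)-4-hydroxy-2,6,6-trimethylcyclohex-2-en-1-yl]-3-methylpenta-2,4-dien-1-yl]triphenylphosphonium bromide
Product: 23 (all-E,3R,6S,3′R,6′S)-3′-{[tert-butyl(dimethyl)silyl]oxy}-ε,ε-caroten-3-ol, via the hydroxy phosphonium ylide 22 (not isolated)
Conditions: NaOMe, MeOH/CH2Cl2, 0 °C to rt; then heptane, 80 °C, dark
Reagents that add atoms: none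
Why: A second Wittig olefination joins the C25 aldehyde to the unsilylated C15 ylide, whose free hydroxyl is tolerated in methanolic methoxide, and thermal Z-to-E equilibration should give the all-E C40 skeleton with both C6 centres untouched and the two rings differentiated (one hydroxyl free, one silylated).

**Step 13**
Reactants: 23 (all-E,3R,6S,3′R,6′S)-3′-{[tert-butyl(dimethyl)silyl]oxy}-ε,ε-caroten-3-ol
Product: 24 (all-E,6S,3′R,6′S)-3′-{[tert-butyl(dimethyl)silyl]oxy}-ε,ε-caroten-3-one
Conditions: activated MnO2 (excess), CH2Cl2, rt, dark, argon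
Reagents that add atoms: none
Why: Manganese dioxide oxidises allylic alcohols selectively under neutral heterogeneous conditions, so only the free C3 hydroxyl becomes the enone and the base-labile C6–H beside it is not epimerised.

**Step 14**
Reactants: 24 (all-E,6S,3′R,6′S)-3′-{[tert-butyl(dimethyl)silyl]oxy}-ε,ε-caroten-3-one
Product: 25 (all-E,3′R,6S,6′S)-3′-hydroxy-ε,ε-caroten-3-one (target)
Conditions: Bu4NF, AcOH (1:1), THF, 0 °C to rt, dark
Reagents that add atoms: none
Why: Fluoride-induced cleavage of the silyl ether buffered with acetic acid keeps the medium non-basic, so the γ-C–H of the new enone and the acid-sensitive allylic alcohol should both survive.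

**Compound list**

1 | 3-(trimethylsilyl)prop-2-ynal | C[Si](C)(C)C#CC=O | starting material
2 | 2-(triphenyl-λ5-phosphanylidene)propanal | CC(C=O)=P(c1ccccc1)(c1ccccc1)c1ccccc1 | starting material
3 | (2E)-2-methyl-5-(trimethylsilyl)pent-2-en-4-ynal | O=C/C(C)=C/C#C[Si](C)(C)C | intermediate
4 | 2-methylpropene | CC(C)=C | starting material
5 | chloromethyl phenyl sulfide | ClCSc1ccccc1 | starting material
6 | potassium chloro(phenylsulfanyl)methanide | [K+].Cl[CH-]Sc1ccccc1 | intermediate (not isolated)
7 | rac-[(2,2-dimethylcyclopropyl)sulfanyl]benzene | CC1(C)CC1Sc1ccccc1 | intermediate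
8 | rac-[2,2-dimethyl-1-(phenylsulfanyl)cyclopropyl]lithium | [Li]C1(Sc2ccccc2)CC1(C)C | intermediate (not isolated)
9 | (2E)-1-[2,2-dimethyl-1-(phenylsulfanyl)cyclopropyl]-2-methyl-5-(trimethylsilyl)pent-2-en-4-yn-1-ol (racemic diastereomer mixture) | CC1(C)CC1(Sc1ccccc1)C(O)/C(C)=C/C#C[Si](C)(C)C | intermediate (not isolated)
10 | rac-3,3-dimethyl-2-[(2E)-5-(trimethylsilyl)pent-2-en-4-yn-2-yl]cyclobutan-1-one | CC1(C)CC(=O)C1/C(C)=C/C#C[Si](C)(C)C | intermediate
11 | (4S)-3,5,5-trimethyl-4-[(trimethylsilyl)ethynyl]cyclohex-2-en-1-one | CC1=CC(=O)CC(C)(C)[C@@H]1C#C[Si](C)(C)C | intermediate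
12 | (1R,4S)-3,5,5-trimethyl-4-[(trimethylsilyl)ethynyl]cyclohex-2-en-1-ol (OH cis to the alkynyl group) | CC1=C[C@H](O)CC(C)(C)[C@@H]1C#C[Si](C)(C)C | intermediate (not isolated)
13 | (1R,4R)-4-ethynyl-3,5,5-trimethylcyclohex-2-en-1-ol (cis) | CC1=C[C@H](O)CC(C)(C)[C@@H]1C#C | intermediate
14 | (1R,4S)-4-ethenyl-3,5,5-trimethylcyclohex-2-en-1-ol (cis) | CC1=C[C@H](O)CC(C)(C)[C@@H]1C=C | intermediate
15 | (3E)-4-[(1S,4R)-4-hydroxy-2,6,6-trimethylcyclohex-2-en-1-yl]but-3-en-2-one | CC1=C[C@H](O)CC(C)(C)[C@@H]1/C=C/C(C)=O | intermediate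
16 | (1E)-1-[(1S,4R)-4-hydroxy-2,6,6-trimethylcyclohex-2-en-1-yl]-3-methylpenta-1,4-dien-3-ol (both C3 epimers) | CC1=C[C@H](O)CC(C)(C)[C@@H]1/C=C/C(C)(O)C=C | intermediate
17 | [(2E,4E)-5-[(1S,4R)-4-hydroxy-2,6,6-trimethylcyclohex-2-en-1-yl]-3-methylpenta-2,4-dien-1-yl]triphenylphosphonium bromide | CC1=C[C@H](O)CC(C)(C)[C@@H]1/C=C/C(C)=C/C[P+](c1ccccc1)(c1ccccc1)c1ccccc1.[Br-] | intermediate
18 | [(2E,4E)-5-[(1S,4R)-4-{[tert-butyl(dimethyl)silyl]oxy}-2,6,6-trimethylcyclohex-2-en-1-yl]-3-methylpenta-2,4-dien-1-yl]triphenylphosphonium bromide | CC1=C[C@H](O[Si](C)(C)C(C)(C)C)CC(C)(C)[C@@H]1/C=C/C(C)=C/C[P+](c1ccccc1)(c1ccccc1)c1ccccc1.[Br-] | intermediate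
19 | (2E,4E,6E)-2,7-dimethylocta-2,4,6-trienedial | O=C/C(C)=C/C=C/C=C(C)/C=O | starting material
20 | {(2E,4E)-5-[(1S,4R)-4-{[tert-butyl(dimethyl)silyl]oxy}-2,6,6-trimethylcyclohex-2-en-1-yl]-3-methylpenta-2,4-dien-1-ylidene}(triphenyl)-λ5-phosphane (silyloxy ylide) | CC1=C[C@H](O[Si](C)(C)C(C)(C)C)CC(C)(C)[C@@H]1/C=C/C(C)=C/[CH-][P+](c1ccccc1)(c1ccccc1)c1ccccc1 | intermediate (not isolated)
21 | (2E,4E,6E,8E,10E,12E)-13-[(1S,4R)-4-{[tert-butyl(dimethyl)silyl]oxy}-2,6,6-trimethylcyclohex-2-en-1-yl]-2,7,11-trimethyltrideca-2,4,6,8,10,12-hexaenal | CC1=C[C@H](O[Si](C)(C)C(C)(C)C)CC(C)(C)[C@@H]1/C=C/C(C)=C/C=C/C(C)=C/C=C/C=C(C)/C=O | intermediate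
22 | {(2E,4E)-5-[(1S,4R)-4-hydroxy-2,6,6-trimethylcyclohex-2-en-1-yl]-3-methylpenta-2,4-dien-1-ylidene}(triphenyl)-λ5-phosphane (hydroxy ylide) | CC1=C[C@H](O)CC(C)(C)[C@@H]1/C=C/C(C)=C/[CH-][P+](c1ccccc1)(c1ccccc1)c1ccccc1 | intermediate (not isolated)
23 | (all-E,3R,6S,3′R,6′S)-3′-{[tert-butyl(dimethyl)silyl]oxy}-ε,ε-caroten-3-ol | CC1=C[C@H](O)CC(C)(C)[C@@H]1/C=C/C(C)=C/C=C/C(C)=C/C=C/C=C(C)/C=C/C=C(C)/C=C/[C@@H]1C(C)=C[C@H](O[Si](C)(C)C(C)(C)C)CC1(C)C | intermediate
24 | (all-E,6S,3′R,6′S)-3′-{[tert-butyl(dimethyl)silyl]oxy}-ε,ε-caroten-3-one | CC1=CC(=O)CC(C)(C)[C@@H]1/C=C/C(C)=C/C=C/C(C)=C/C=C/C=C(C)/C=C/C=C(C)/C=C/[C@@H]1C(C)=C[C@H](O[Si](C)(C)C(C)(C)C)CC1(C)C | intermediate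
25 | (all-E,3′R,6S,6′S)-3′-hydroxy-ε,ε-caroten-3-one | CC1=CC(=O)CC(C)(C)[C@@H]1/C=C/C(C)=C/C=C/C(C)=C/C=C/C=C(C)/C=C/C=C(C)/C=C/[C@@H]1C(C)=C[C@H](O)CC1(C)C | target

**Step count and risks**

Total step count: 14. Longest linear sequence: 13 steps (steps 2 to 14; step 1 supplies 3 to step 3).

Steps most likely to fail:

1. Step 4 (Proposed new method). What may go wrong: weak enantiofacial discrimination in the ring closure, partial racemisation of the product through acid-induced dienol formation, or diversion into a proton-initiated 1,2-acyl shift. Fallback with known chemistry, setting out from 10: an achiral Lewis acid (EtAlCl2, CH2Cl2, −78 to 0 °C; the known acid-promoted 2-vinylcyclobutanone-to-cyclohexenone rearrangement) would give racemic 3,5,5-trimethyl-4-[(trimethylsilyl)ethynyl]cyclohex-2-en-1-one F1. Reduction of F1 with the catalyst and borane of step 5, the carbonate treatment being left out, converts the two enantiomers into alcohols epimeric at C4, namely 12 and (1R,4R)-3,5,5-trimethyl-4-[(trimethylsilyl)ethynyl]cyclohex-2-en-1-ol F2. These are diastereomers and should separate on silica. Isolated 12 is desilylated (K2CO3, MeOH) and the route is rejoined at 13.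

2. Step 5. What may go wrong: poor facial selectivity, because catalyst control has to override whatever bias the ring has (the axial C5 methyl and the C4 substituent shield opposite faces). Fallback, setting out from 11: substrate-controlled Luche reduction (NaBH4, CeCl3·7H2O, MeOH, −78 °C) and separation of the two carbinol epimers. The cis epimer is 12. The trans epimer, (1S,4S)-3,5,5-trimethyl-4-[(trimethylsilyl)ethynyl]cyclohex-2-en-1-ol F3, is inverted by a Mitsunobu reaction (4-nitrobenzoic acid, PPh3, DIAD, THF) to (1R,4S)-3,5,5-trimethyl-4-[(trimethylsilyl)ethynyl]cyclohex-2-en-1-yl 4-nitrobenzoate F4. Methanolysis (K2CO3, MeOH) removes ester and silyl group together and returns to the route at 13.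

3. Step 7. What may go wrong: sluggish metathesis of a vinyl group flanked by the quaternary carbon, and migration of the alkene into conjugation with the ring alkene. Fallback, setting out from 13 and bypassing steps 6 to 9: palladium-catalysed hydrostannation (Bu3SnH, PdCl2(PPh3)2, THF) should give (1R,4S)-3,5,5-trimethyl-4-[(E)-2-(tributylstannyl)ethenyl]cyclohex-2-en-1-ol F5. Stille coupling with (E)-3-iodobut-2-en-1-ol (Pd2(dba)3, AsPh3, NMP, rt) then gives (2E,4E)-5-[(1S,4R)-4-hydroxy-2,6,6-trimethylcyclohex-2-en-1-yl]-3-methylpenta-2,4-dien-1-ol F6 with both alkene geometries fixed by the coupling partners. PPh3·HBr in MeOH converts F6 into 17, where the route is rejoined.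

**Further compounds**

F1 | step 4 | rac-3,5,5-trimethyl-4-[(trimethylsilyl)ethynyl]cyclohex-2-en-1-one | CC1=CC(=O)CC(C)(C)C1C#C[Si](C)(C)C
F2 | step 4 | (1R,4R)-3,5,5-trimethyl-4-[(trimethylsilyl)ethynyl]cyclohex-2-en-1-ol | CC1=C[C@H](O)CC(C)(C)[C@H]1C#C[Si](C)(C)C
F3 | step 5 | (1S,4S)-3,5,5-trimethyl-4-[(trimethylsilyl)ethynyl]cyclohex-2-en-1-ol | CC1=C[C@@H](O)CC(C)(C)[C@@H]1C#C[Si](C)(C)C
F4 | step 5 | (1R,4S)-3,5,5-trimethyl-4-[(trimethylsilyl)ethynyl]cyclohex-2-en-1-yl 4-nitrobenzoate | CC1=C[C@H](OC(=O)c2ccc(cc2)[N+](=O)[O-])CC(C)(C)[C@@H]1C#C[Si](C)(C)C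
F5 | step 7 | (1R,4S)-3,5,5-trimethyl-4-[(E)-2-(tributylstannyl)ethenyl]cyclohex-2-en-1-ol | CC1=C[C@H](O)CC(C)(C)[C@@H]1/C=C/[Sn](CCCC)(CCCC)CCCC
F6 | step 7 | (2E,4E)-5-[(1S,4R)-4-hydroxy-2,6,6-trimethylcyclohex-2-en-1-yl]-3-methylpenta-2,4-dien-1-ol | CC1=C[C@H](O)CC(C)(C)[C@@H]1/C=C/C(C)=C/CO
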